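The readings were generated by integration for an exercise; noise was put on by code.

**Mean stay.** The easy step is the feed: electrophile enters at a steady rate, so a portion has stayed on average 7.50 min by 10 min. I must decide whether the next runs should spread the equivalents of nucleophile or the time, so I want the powers of ten of electrophile that this stay removes.

in all of them: gas 14 mM (held)
- delta: electrophile 0.17 M (fed, over 5.0 min); nucleophile 1.5 equiv; run made earlier; the fed solution adds 0.25 times the starting volume
- beta: electrophile 0.50 M (fed, over 5.0 min); nucleophile 1.5 equiv; run made earlier; the fed solution adds 0.25 times the starting volume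
- Friday's: electrophile 0.25 M (fed, over 5.0 min); nucleophile 1.50 equiv; the fed solution adds 0.25 times the starting volume; time 10 min
- Thursday's: electrophile 0.25 M (fed, over 5.0 min); nucleophile 2.20 equiv; the fed solution adds 0.25 times the starting volume; time 10 min
- Tuesday's: electrophile 0.25 M (fed, over 5.0 min); nucleophile 3.40 equiv; the fed solution adds 0.25 times the starting volume; time 10 min

| run | time / s | electrophile / % | target / % |
|---|---|---|---|
| delta | 10.0 | 1.8 | 0.7 |
| delta | 20.0 | 7.8 | 0 |
| delta | 30.0 | 11.3 | 1.3 |
| delta | 60.0 | 18.6 | 2.8 |
| delta | 120 | 33.4 | 6.9 |
| beta | 25.0 | 6.7 | 0.6 |
| beta | 50.0 | 13.7 | 2.8 |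
| beta | 80.0 | 20.3 | 8.2 |
| beta | 90.0 | 21.7 | 10.2 |
| beta | 120 | 25.8 | 13.1 |

(standard deviation of a reading: 1 percentage point)
- charges are per starting volume, the dose included; the dosed solution carries all of it
- the analysis behind the earlier runs scatters by 1 percentage point, standard deviation
- at the start none of the gas is in solution
- a reading or a percentage of target counts all its forms, free or not
- percentages count the whole charge, also what has not yet gone in
* part of the electrophile that has reacted at the end, Friday's
* part of the electrophile that has reacted at the end, Thursday's
* part of the electrophile that has reacted at the end, Tuesday's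
* what raising the equivalents of nucleophile from its lowest to its highest value here does to the part of the electrophile that has reacted (changes below 5 percentage points count as none) (it rises / it falls / no change)

**Reading the rate.** At 120 s in the beta run, target stands at 13.1% and electrophile at 25.8%. I take electrophile as having risen evenly from nothing and nucleophile as standing at its charge, which gives a rate constant of 0.677 M⁻¹ min⁻¹, a reading from points that scatter by 1 percentage point. In common logarithms this becomes the decade rate 0.294 M⁻¹ min⁻¹: the powers of ten of electrophile lost per unit time and per molar of free nucleophile. Multiplied by [nucleophile], it is a pseudo-first-order rate written in logarithms.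

**My reckoning.** At full volume the nucleophile charge is 300 mM on Friday's, 440 mM on Thursday's and 680 mM on Tuesday's. Over the mean stay these give 0.662, 0.970 and 1.50 decades, so I reckon 78.2%, 89.3% and 96.8% reacted. These figures hold nucleophile at its whole charge, though target forms from it, so I read them as high. Because Tuesday's recipe gets more decades than Friday's, I keep the spread of equivalents on the next runs and leave the time as it is.

**The forecast.** The forecast stands lower than my reckoning , at 60%, 75% and 88%, and of the part reacted as the equivalents go up it says: it rises. Its ground: “Nucleophile speeds the reaction, so conversion rises.”

**The flask.** Friday's, Thursday's and Tuesday's give 56.5%, 73.3% and 89.6% reacted, so the part reacted climbs by 33 points from the lowest equivalents to the highest (it rises), and the forecast held.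

    electrophile + nucleophile → acid set free + target (k = 0.760 M⁻¹ min⁻¹)
    nucleophile + acid set free ⇌ protonated nucleophile, settled at all times (K = 2600 M⁻¹)
    acid set free + free base ⇌ salt of the base (K = 65000 M⁻¹, k = 5.40 M⁻¹ min⁻¹)
    crystals ⇌ target, rate k4*(cs4 - [target]) while solid is left; crystals form when [target] > cs4 (solubility = 0.150 M, k = 5.10 min⁻¹)
    gas ⇌ free base, rate k5*(csat - [free base]) (kL = 5.70 min⁻¹)

**Decades again.** The rate of gas transfer changes nothing in Friday's answer. Free nucleophile on Friday's falls from 55.2% to 24.9% of its charge between the end of the feed and 10 min, and the mean of these two is 120 mM, so the decade rate gives 0.177 decades, and electrophile lost 0.183. Over the same span on Tuesday's the mean is 384 mM, which gives 0.565 decades, and electrophile, going from 41.7% to 10.4%, lost 0.603.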